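**Retrosynthetic overview**
1. The C6 alcohol and the C8 ester come last from one cyclic β-hydroxy enone: an Evans–Tishchenko reduction with an O-silylated 4-hydroxybenzaldehyde acylates O8 and sets C6 anti to C8.
2. The ten-membered ring (the only ring formed) is closed at C5–C6 by Nozaki–Hiyama–Kishi addition of a (Z)-vinyl iodide to an aldehyde; allylic oxidation then gives the enone.
3. C7 and C8 are set together by an auxiliary-controlled syn aldol that makes the C7–C8 bond.
4. The C4=C5 (Z) olefin comes from syn-carbocupration of propyne by an alkylcopper (C3–C4 bond), trapped with iodine.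
5. Key step: the C1=C10 (Z) olefin with C2, C3, C8, C9 and its methyl is cut out of the benzene ring of 4-methylanisole by Birch reduction, then ozonolysis of only the enol ether double bond.

Assumption: the SMILES is taken literally (both ring olefins Z, the three stereocentres all S); germacrane atom numbers are used for positions (C1=C10, C4=C5, C6–OH, C7–isopropyl, C8–O-aroyl).

**Step 1**
Reactants: 1 4-methylanisole (1-methoxy-4-methylbenzene)
Product: 2 1-methoxy-4-methylcyclohexa-1,4-diene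
Conditions: Li, NH3 (l), THF, tBuOH, −78 → −33 °C; then NH4Cl
Reagents that add atoms: none
Why: Birch reduction protonates the ring carbons that carry no donor group, so the methoxy and the methyl group each end up on one of the two isolated double bonds of the 1,4-diene (dearomatisation, no stereocentre).

**Step 2**
Reactants: 2 1-methoxy-4-methylcyclohexa-1,4-diene
Product: 4 methyl (3Z)-6,6-dimethoxy-4-methylhex-3-enoate, via aldehyde ester 3 (not isolated)
Conditions: O3 (1.0 equiv, Sudan Red 7B end point), CH2Cl2/MeOH, −78 °C; Me2S, → rt; then HC(OMe)3, TsOH (cat.), rt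
Reagents that add atoms: ozone, [O-][O+]=O; trimethyl orthoformate, COC(OC)OC
Why: Chemoselective ozonolysis cleaves only the electron-rich enol ether double bond, so the surviving trisubstituted olefin keeps the cis geometry imposed by the former ring (this fixes C1=C10 as Z) and the two termini emerge differentiated as ester and aldehyde, the latter acetalised in the same flask.

**Step 3**
Reactants: 4 methyl (3Z)-6,6-dimethoxy-4-methylhex-3-enoate
Product: 5 (3Z)-6,6-dimethoxy-4-methylhex-3-en-1-ol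
Conditions: LiAlH4, Et2O, 0 °C; then H2O, NaOH (aq)
Reagents that add atoms: none
Why: Hydride reduction of the ester to the primary alcohol leaves the acetal and the isolated olefin untouched.

**Step 4**
Reactants: 5 (3Z)-6,6-dimethoxy-4-methylhex-3-en-1-ol
Product: 6 (3Z)-6-bromo-1,1-dimethoxy-3-methylhex-3-ene
Conditions: CBr4, PPh3, pyridine, CH2Cl2, 0 °C
Reagents that add atoms: tetrabromomethane, BrC(Br)(Br)Br
Why: Appel bromination of the primary alcohol runs under buffered, essentially neutral conditions that the acetal and the olefin tolerate.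

**Step 5**
Reactants: 6 (3Z)-6-bromo-1,1-dimethoxy-3-methylhex-3-ene; 7 propyne
Product: 11 (1Z,5Z)-1-iodo-8,8-dimethoxy-2,6-dimethylocta-1,5-diene, via Grignard reagent 8 (not isolated), via alkylcopper 9 (not isolated), via alkenylcopper 10 (not isolated)
Conditions: Mg, Et2O, rt; CuBr·SMe2, Et2O/Me2S, −45 °C; 7, −25 °C; I2, THF, −50 → 0 °C
Reagents that add atoms: iodine, II
Why: Normant carbocupration adds the alkyl group and copper to the same face of propyne (carbon to the internal, copper to the terminal position) and iodinolysis proceeds with retention, so the chain and the iodine are cis and the C4=C5 olefin is set as Z.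

**Step 6**
Reactants: 11 (1Z,5Z)-1-iodo-8,8-dimethoxy-2,6-dimethylocta-1,5-diene
Product: 12 (3Z,7Z)-8-iodo-3,7-dimethylocta-3,7-dienal
Conditions: LiBF4, MeCN/H2O (50:1), rt; used crude at once
Reagents that add atoms: water, O
Why: Mild Lewis-acid hydrolysis of the dimethyl acetal frees the aldehyde without moving the β,γ-double bond into conjugation.

**Step 7**
Reactants: 13 (4R)-4-benzyl-1,3-thiazolidine-2-thione; 14 3-methylbutanoyl chloride
Product: 15 (4R)-4-benzyl-3-(3-methylbutanoyl)-1,3-thiazolidine-2-thione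
Conditions: Et3N, DMAP (cat.), CH2Cl2, 0 °C → rt
Reagents that add atoms: none
Why: Simple N-acylation installs the chiral auxiliary on the isovaleryl unit that will become C6, C7 and the isopropyl group.

**Step 8**
Reactants: 15 (4R)-4-benzyl-3-(3-methylbutanoyl)-1,3-thiazolidine-2-thione; 12 (3Z,7Z)-8-iodo-3,7-dimethylocta-3,7-dienal
Product: 17 (2R,3S,5Z,9Z)-1-[(4R)-4-benzyl-2-sulfanylidene-1,3-thiazolidin-3-yl]-3-hydroxy-10-iodo-5,9-dimethyl-2-(propan-2-yl)deca-5,9-dien-1-one, via titanium enolate 16 (not isolated)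
Conditions: 15, TiCl4 (1.05 equiv), iPr2NEt (1.1 equiv), N-methylpyrrolidin-2-one (1.1 equiv), CH2Cl2, 0 °C; then 12, −78 → 0 °C; NH4Cl (aq)
Reagents that add atoms: none
Why: Crimmins titanium aldol: the (Z)-enolate reacts through a non-chelated Zimmerman–Traxler chair on the face away from the benzyl group, giving the Evans-syn adduct whose two new centres are C7 and C8 with the configuration and syn relationship of the target.

**Step 9**
Reactants: 17 (2R,3S,5Z,9Z)-1-[(4R)-4-benzyl-2-sulfanylidene-1,3-thiazolidin-3-yl]-3-hydroxy-10-iodo-5,9-dimethyl-2-(propan-2-yl)deca-5,9-dien-1-one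
Product: 18 (2R,3S,5Z,9Z)-3-hydroxy-10-iodo-5,9-dimethyl-2-(propan-2-yl)deca-5,9-dienal
Conditions: iBu2AlH (2.2 equiv), CH2Cl2, −78 °C; then KNaC4H4O6 (aq)
Reagents that add atoms: none
Why: The activated thioimide is reduced by the aluminium hydride to a stable tetrahedral adduct that collapses to the aldehyde only on work-up, so the auxiliary is removed in one step without over-reduction or epimerisation.

**Step 10**
Reactants: 18 (2R,3S,5Z,9Z)-3-hydroxy-10-iodo-5,9-dimethyl-2-(propan-2-yl)deca-5,9-dienal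
Product: 20 (1S,2R,3RS,4Z,8Z)-5,9-dimethyl-2-(propan-2-yl)cyclodeca-4,8-diene-1,3-diol, via alkenylchromium 19 (not isolated)
Conditions: CrCl2 (6 equiv), NiCl2 (2 mol %), DMSO/THF, 0.003 M (slow addition), rt
Reagents that add atoms: none
Why: Intramolecular Nozaki–Hiyama–Kishi reaction: the alkenylchromium forms with retention of the (Z) geometry and adds chemoselectively to the aldehyde beside the free hydroxyl, closing the ten-membered ring at C5–C6; the new C6 carbinol is an epimer mixture that the next step erases.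

**Step 11**
Reactants: 20 (1S,2R,3RS,4Z,8Z)-5,9-dimethyl-2-(propan-2-yl)cyclodeca-4,8-diene-1,3-diol
Product: 21 (2Z,6Z,9S,10R)-9-hydroxy-3,7-dimethyl-10-(propan-2-yl)cyclodeca-2,6-dien-1-one
Conditions: MnO2 (activated, excess), CH2Cl2, rt
Reagents that add atoms: none
Why: MnO2 oxidises only the allylic alcohol, so both C6 epimers converge on one β-hydroxy enone under neutral conditions that avoid retro-aldol opening and dehydration.

**Step 12**
Reactants: 21 (2Z,6Z,9S,10R)-9-hydroxy-3,7-dimethyl-10-(propan-2-yl)cyclodeca-2,6-dien-1-one; 22 4-{[tert-butyl(dimethyl)silyl]oxy}benzaldehyde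
Product: 23 (1S,2S,3S,4Z,8Z)-3-hydroxy-5,9-dimethyl-2-(propan-2-yl)cyclodeca-4,8-dien-1-yl 4-{[tert-butyl(dimethyl)silyl]oxy}benzoate
Conditions: 22 (6 equiv), SmI2 (0.3 equiv, premixed with 22), THF, −10 °C
Reagents that add atoms: none
Why: Evans–Tishchenko reduction: the C8 hydroxyl forms a samarium-bound hemiacetal with 22 that delivers hydride intramolecularly to the C6 carbonyl through a chair-like six-membered transition state, giving the 1,3-anti alcohol (6S) and leaving the aroyl group on O8 in the same operation.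

**Step 13**
Reactants: 23 (1S,2S,3S,4Z,8Z)-3-hydroxy-5,9-dimethyl-2-(propan-2-yl)cyclodeca-4,8-dien-1-yl 4-{[tert-butyl(dimethyl)silyl]oxy}benzoate
Product: 24 (1S,2S,3S,4Z,8Z)-3-hydroxy-5,9-dimethyl-2-(propan-2-yl)cyclodeca-4,8-dien-1-yl 4-hydroxybenzoate
Conditions: Bu4NF, AcOH, THF, 0 °C
Reagents that add atoms: none
Why: Buffered fluoride cleaves the aryl silyl ether selectively; the acetic acid buffer suppresses acyl migration between O8 and O6 and ester cleavage.

**Compound list**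
1 | 4-methylanisole | COc1ccc(C)cc1 | starting material
2 | 1-methoxy-4-methylcyclohexa-1,4-diene | COC1=CCC(C)=CC1 | intermediate
3 | methyl (3Z)-4-methyl-6-oxohex-3-enoate | O=CC/C(C)=C\CC(=O)OC | intermediate
4 | methyl (3Z)-6,6-dimethoxy-4-methylhex-3-enoate | COC(OC)C/C(C)=C\CC(=O)OC | intermediate
5 | (3Z)-6,6-dimethoxy-4-methylhex-3-en-1-ol | COC(OC)C/C(C)=C\CCO | intermediate
6 | (3Z)-6-bromo-1,1-dimethoxy-3-methylhex-3-ene | COC(OC)C/C(C)=C\CCBr | intermediate
7 | propyne | CC#C | starting material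
8 | [(3Z)-6,6-dimethoxy-4-methylhex-3-en-1-yl]magnesium bromide | COC(OC)C/C(C)=C\CC[Mg]Br | intermediate
9 | [(3Z)-6,6-dimethoxy-4-methylhex-3-en-1-yl]copper | COC(OC)C/C(C)=C\CC[Cu] | intermediate
10 | [(1Z,5Z)-8,8-dimethoxy-2,6-dimethylocta-1,5-dien-1-yl]copper | COC(OC)C/C(C)=C\CC/C(C)=C\[Cu] | intermediate
11 | (1Z,5Z)-1-iodo-8,8-dimethoxy-2,6-dimethylocta-1,5-diene | COC(OC)C/C(C)=C\CC/C(C)=C\I | intermediate
12 | (3Z,7Z)-8-iodo-3,7-dimethylocta-3,7-dienal | O=CC/C(C)=C\CC/C(C)=C\I | intermediate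
13 | (4R)-4-benzyl-1,3-thiazolidine-2-thione | S=C1N[C@H](Cc2ccccc2)CS1 | starting material
14 | 3-methylbutanoyl chloride | CC(C)CC(=O)Cl | starting material
15 | (4R)-4-benzyl-3-(3-methylbutanoyl)-1,3-thiazolidine-2-thione | CC(C)CC(=O)N1[C@H](Cc2ccccc2)CSC1=S | intermediate
16 | trichloro({(1Z)-1-[(4R)-4-benzyl-2-sulfanylidene-1,3-thiazolidin-3-yl]-3-methylbut-1-en-1-yl}oxy)titanium | CC(C)/C=C(\O[Ti](Cl)(Cl)Cl)N1[C@H](Cc2ccccc2)CSC1=S | intermediate
17 | (2R,3S,5Z,9Z)-1-[(4R)-4-benzyl-2-sulfanylidene-1,3-thiazolidin-3-yl]-3-hydroxy-10-iodo-5,9-dimethyl-2-(propan-2-yl)deca-5,9-dien-1-one | O=C([C@H](C(C)C)[C@@H](O)C/C(C)=C\CC/C(C)=C\I)N1[C@H](Cc2ccccc2)CSC1=S | intermediate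
18 | (2R,3S,5Z,9Z)-3-hydroxy-10-iodo-5,9-dimethyl-2-(propan-2-yl)deca-5,9-dienal | O=C[C@H](C(C)C)[C@@H](O)C/C(C)=C\CC/C(C)=C\I | intermediate
19 | dichloro[(1Z,5Z,8S,9R)-8-hydroxy-2,6-dimethyl-10-oxo-9-(propan-2-yl)deca-1,5-dien-1-yl]chromium | O=C[C@H](C(C)C)[C@@H](O)C/C(C)=C\CC/C(C)=C\[Cr](Cl)Cl | intermediate
20 | (1S,2R,3RS,4Z,8Z)-5,9-dimethyl-2-(propan-2-yl)cyclodeca-4,8-diene-1,3-diol (both C3 epimers) | C/C1=C/C(O)[C@H](C(C)C)[C@@H](O)C/C(C)=C\CC1 | intermediate
21 | (2Z,6Z,9S,10R)-9-hydroxy-3,7-dimethyl-10-(propan-2-yl)cyclodeca-2,6-dien-1-one | C/C1=C/C(=O)[C@H](C(C)C)[C@@H](O)C/C(C)=C\CC1 | intermediate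
22 | 4-{[tert-butyl(dimethyl)silyl]oxy}benzaldehyde | CC(C)(C)[Si](C)(C)Oc1ccc(C=O)cc1 | starting material
23 | (1S,2S,3S,4Z,8Z)-3-hydroxy-5,9-dimethyl-2-(propan-2-yl)cyclodeca-4,8-dien-1-yl 4-{[tert-butyl(dimethyl)silyl]oxy}benzoate | C/C1=C/[C@H](O)[C@H](C(C)C)[C@@H](OC(=O)c2ccc(O[Si](C)(C)C(C)(C)C)cc2)C/C(C)=C\CC1 | intermediate
24 | (1S,2S,3S,4Z,8Z)-3-hydroxy-5,9-dimethyl-2-(propan-2-yl)cyclodeca-4,8-dien-1-yl 4-hydroxybenzoate | C/C1=C/[C@H](O)[C@H](C(C)C)[C@@H](OC(=O)c2ccc(O)cc2)C/C(C)=C\CC1 | target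

**Step count and risks**
Total step count: 13. Longest linear sequence: 12 steps (steps 1–6 and 8–13, from 4-methylanisole).

The three steps most likely to fail:

Step 8. The β,γ-unsaturated aldehyde 12 may isomerise or react poorly with the strongly Lewis-acidic titanium enolate. The fallback sets out from 12 and comes back at 18, replacing the titanium thioimide aldol by a boron oxazolidinone aldol with reductive removal of the auxiliary. (4R)-4-Benzyl-1,3-oxazolidin-2-one is acylated with 14 (nBuLi, THF, −78 °C) to give (4R)-4-benzyl-3-(3-methylbutanoyl)-1,3-oxazolidin-2-one F1. Its dibutylboron (Z)-enolate (Bu2BOTf, Et3N, CH2Cl2, −78 °C) adds to 12 to give the Evans-syn adduct (4R)-4-benzyl-3-[(2R,3S,5Z,9Z)-3-hydroxy-10-iodo-5,9-dimethyl-2-(propan-2-yl)deca-5,9-dienoyl]-1,3-oxazolidin-2-one F2. LiBH4 (THF/MeOH, 0 °C) reduces this to (2S,3S,5Z,9Z)-10-iodo-5,9-dimethyl-2-(propan-2-yl)deca-5,9-diene-1,3-diol F3, and selective oxidation of the primary alcohol (TEMPO, PhI(OAc)2, CH2Cl2) gives 18.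

Step 10. Closing a ten-membered ring competes with oligomerisation, and the unprotected β-hydroxy aldehyde is fragile. The fallback sets out from 17 and comes back at 21, closing the same C5–C6 bond by anionic acylation instead. Aminolysis of the thioimide (MeONHMe·HCl, imidazole, CH2Cl2) gives the Weinreb amide (2R,3S,5Z,9Z)-3-hydroxy-10-iodo-N-methoxy-N,5,9-trimethyl-2-(propan-2-yl)deca-5,9-dienamide F4. Silylation (Et3SiOTf, 2,6-lutidine) gives (2R,3S,5Z,9Z)-10-iodo-N-methoxy-N,5,9-trimethyl-2-(propan-2-yl)-3-[(triethylsilyl)oxy]deca-5,9-dienamide F5. Iodine–lithium exchange (tBuLi, 2.1 equiv, THF, −78 °C, high dilution) triggers intramolecular acylation to (2Z,6Z,9S,10R)-3,7-dimethyl-10-(propan-2-yl)-9-[(triethylsilyl)oxy]cyclodeca-2,6-dien-1-one F6, and HF·pyridine (THF, 0 °C) releases 21.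

Step 12. The hydride transfer must reach a conjugated, ring-constrained ketone, and the electron-rich aldehyde is a modest hydride donor. The fallback sets out from 21 and comes back at 23, separating acylation from reduction. Esterification of the only hydroxyl with 4-{[tert-butyl(dimethyl)silyl]oxy}benzoic acid (EDC·HCl, DMAP, CH2Cl2) gives (1S,2R,4Z,8Z)-5,9-dimethyl-3-oxo-2-(propan-2-yl)cyclodeca-4,8-dien-1-yl 4-{[tert-butyl(dimethyl)silyl]oxy}benzoate F7. Reagent-controlled 1,2-reduction of the enone ((S)-2-methyl-CBS-oxazaborolidine, catecholborane, toluene, −78 °C; the catalyst antipode is confirmed on the first run) then gives 23.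

**Further compounds**
F1 | step 8 | (4R)-4-benzyl-3-(3-methylbutanoyl)-1,3-oxazolidin-2-one | CC(C)CC(=O)N1[C@H](Cc2ccccc2)COC1=O
F2 | step 8 | (4R)-4-benzyl-3-[(2R,3S,5Z,9Z)-3-hydroxy-10-iodo-5,9-dimethyl-2-(propan-2-yl)deca-5,9-dienoyl]-1,3-oxazolidin-2-one | O=C([C@H](C(C)C)[C@@H](O)C/C(C)=C\CC/C(C)=C\I)N1[C@H](Cc2ccccc2)COC1=O
F3 | step 8 | (2S,3S,5Z,9Z)-10-iodo-5,9-dimethyl-2-(propan-2-yl)deca-5,9-diene-1,3-diol | OC[C@H](C(C)C)[C@@H](O)C/C(C)=C\CC/C(C)=C\I
F4 | step 10 | (2R,3S,5Z,9Z)-3-hydroxy-10-iodo-N-methoxy-N,5,9-trimethyl-2-(propan-2-yl)deca-5,9-dienamide | CON(C)C(=O)[C@H](C(C)C)[C@@H](O)C/C(C)=C\CC/C(C)=C\I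
F5 | step 10 | (2R,3S,5Z,9Z)-10-iodo-N-methoxy-N,5,9-trimethyl-2-(propan-2-yl)-3-[(triethylsilyl)oxy]deca-5,9-dienamide | CON(C)C(=O)[C@H](C(C)C)[C@@H](O[Si](CC)(CC)CC)C/C(C)=C\CC/C(C)=C\I
F6 | step 10 | (2Z,6Z,9S,10R)-3,7-dimethyl-10-(propan-2-yl)-9-[(triethylsilyl)oxy]cyclodeca-2,6-dien-1-one | C/C1=C/C(=O)[C@H](C(C)C)[C@@H](O[Si](CC)(CC)CC)C/C(C)=C\CC1
F7 | step 12 | (1S,2R,4Z,8Z)-5,9-dimethyl-3-oxo-2-(propan-2-yl)cyclodeca-4,8-dien-1-yl 4-{[tert-butyl(dimethyl)silyl]oxy}benzoate | C/C1=C/C(=O)[C@H](C(C)C)[C@@H](OC(=O)c2ccc(O[Si](C)(C)C(C)(C)C)cc2)C/C(C)=C\CC1
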